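**Plan**

1. Retrosynthesis: the nineteen benzyl ethers and the two gallate esters come off first. The two C4–C8 interflavan bonds are then cut, each back to a C4 cation equivalent of benzylated (−)-epicatechin. Last, ring C of the terminal catechin unit is cut at C4–C4a and O1–C8a into a 3,5-dioxygenated aryne (ring A) and an O1–C2–C3–C4 chain that carries ring B.
2. Forward: the C2–C3–C4 chain is built from 3,4-bis(benzyloxy)benzaldehyde and ring C is annulated onto ring A in one operation. The oligomer then grows upward (monomer cation + terminal unit, then monomer cation + dimer), the gallates go on last, and all benzyl groups leave together.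
3. Enabling feature: ring A is a phloroglucinol ring, so its C5 oxygen is ortho to C4a. An aryne across C4a–C8a is therefore polarized: the C2 alkoxide adds at C8a and the carbanion appears at C4a, 6-exo to the C4 chloride.
4. Stereochemistry: C2 and C3 of the terminal unit come from a Sharpless kinetic resolution (erythro epoxy alcohol) and pass through the annulation untouched (2,3-trans). C2 and C3 of the two upper units come from (−)-epicatechin. Both C4 centers arise by attack on the C4 cation anti to the C3 oxygen (4β).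
5. The terminal 3-hydroxyl is carried as a benzyl ether from the fragment stage, so only the two upper 3-hydroxyls are free for galloylation.

Key step: step 9

Remark: the target is read as epicatechin 3-O-gallate-(4β→8)-epicatechin 3-O-gallate-(4β→8)-catechin (upper and middle units 2R,3R with 3,4-trans C4 bonds, terminal unit 2R,3S). 3,4-Bis(benzyloxy)benzaldehyde, 3,5-bis(benzyloxy)phenol, (−)-epicatechin and 3,4,5-tris(benzyloxy)benzoic acid are taken as purchasable.

**Route**

Step 1
Reactants: 1 3,4-bis(benzyloxy)benzaldehyde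
Product: 2 rac-1-[3,4-bis(benzyloxy)phenyl]prop-2-en-1-ol
Conditions: CH2=CHMgBr, THF, 0 °C; aq NH4Cl
Reagents that add atoms: vinylmagnesium bromide, C=C[Mg]Br
Why: Grignard 1,2-addition to the non-enolizable aryl aldehyde should give the racemic secondary allylic alcohol needed for the kinetic resolution.

Step 2
Reactants: 2 rac-1-[3,4-bis(benzyloxy)phenyl]prop-2-en-1-ol
Product: 3 (R)-[3,4-bis(benzyloxy)phenyl][(2S)-oxiran-2-yl]methanol (erythro epoxy alcohol)
Conditions: Ti(OiPr)4 (cat.), D-(−)-DIPT (cat.), t-BuOOH (0.55 equiv), 4 Å MS, CH2Cl2, −20 °C; chromatographic separation from unreacted (R)-2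
Reagents that add atoms: tert-butyl hydroperoxide, CC(C)(C)OO
Why: Sharpless kinetic resolution (Katsuki–Sharpless epoxidation): with the D-(−)-tartrate catalyst the (S)-alcohol should be epoxidized fast and on the alkene face that leads to the erythro epoxy alcohol, so the catalyst sets the epoxide carbon (future C3) and selects the carbinol carbon (future C2).

Step 3
Reactants: 3 (R)-[3,4-bis(benzyloxy)phenyl][(2S)-oxiran-2-yl]methanol
Product: 4 {(R)-[3,4-bis(benzyloxy)phenyl][(2S)-oxiran-2-yl]methoxy}triethylsilane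
Conditions: Et3SiCl, imidazole, CH2Cl2, 0 °C
Reagents that add atoms: chlorotriethylsilane, CC[Si](Cl)(CC)CC
Why: Silylation of the secondary alcohol masks the future O1 as a fluoride-labile ether that later serves as the latent alkoxide.

Step 4
Reactants: 4 {(R)-[3,4-bis(benzyloxy)phenyl][(2S)-oxiran-2-yl]methoxy}triethylsilane
Product: 5 (1R,2R)-1-[3,4-bis(benzyloxy)phenyl]-3-chloro-1-(triethylsilyloxy)propan-2-ol
Conditions: LiCl, AcOH, THF, rt
Reagents that add atoms: lithium chloride, [Li+].[Cl-]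
Why: SN2 opening of the terminal epoxide by chloride at the primary carbon (halohydrin formation) should leave the C3 configuration untouched and free the C3 hydroxyl.

Step 5
Reactants: 5 (1R,2R)-1-[3,4-bis(benzyloxy)phenyl]-3-chloro-1-(triethylsilyloxy)propan-2-ol
Product: 6 {(1R,2R)-2-(benzyloxy)-1-[3,4-bis(benzyloxy)phenyl]-3-chloropropoxy}triethylsilane
Conditions: 2-benzyloxy-1-methylpyridinium triflate, MgO, PhCF3, 83 °C
Reagents that add atoms: 2-benzyloxy-1-methylpyridinium triflate, C[n+]1ccccc1OCc1ccccc1.[O-]S(=O)(=O)C(F)(F)F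
Why: Neutral O-benzylation by thermal benzyl transfer from the pyridinium salt should etherify the C3 hydroxyl without base, so that neither epoxide re-closure onto the chloride nor silyl migration is triggered.

Step 6
Reactants: 7 3,5-bis(benzyloxy)phenol
Product: 8 3,5-bis(benzyloxy)phenyl N-isopropylcarbamate
Conditions: i-PrNCO, Et3N (cat.), CH2Cl2, rt
Reagents that add atoms: isopropyl isocyanate, CC(C)N=C=O
Why: Carbamoylation of the phenol with an isocyanate installs a cleavable directing group for ortho-metalation.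

Step 7
Reactants: 8 3,5-bis(benzyloxy)phenyl N-isopropylcarbamate
Product: 12 3,5-bis(benzyloxy)-2-(trimethylsilyl)phenyl N-isopropylcarbamate, via N-silyl carbamate 9 (not isolated), via ortho-lithiated carbamate 10 (not isolated), via C-silylated N-silyl carbamate 11 (not isolated)
Conditions: t-BuMe2SiOTf, TMEDA, Et2O, 0 °C to rt; n-BuLi, TMEDA, −78 °C; Me3SiCl, −78 °C to rt; aq NaHSO4
Reagents that add atoms: chlorotrimethylsilane, C[Si](C)(C)Cl
Why: Directed ortho-metalation: after in situ N-silylation the carbamate should direct n-BuLi to the ring carbon flanked by the carbamate and a benzyloxy group (the two ortho positions are equivalent), and silyl quench followed by N–Si hydrolysis on work-up gives the ortho-silyl carbamate.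

Step 8
Reactants: 12 3,5-bis(benzyloxy)-2-(trimethylsilyl)phenyl N-isopropylcarbamate
Product: 14 3,5-bis(benzyloxy)-2-(trimethylsilyl)phenyl trifluoromethanesulfonate, via silylphenoxide 13 (not isolated)
Conditions: DBU, Et2NH, MeCN, 40 °C; then PhNTf2, rt
Reagents that add atoms: N-phenylbis(trifluoromethanesulfonimide), O=S(=O)(N(c1ccccc1)S(=O)(=O)C(F)(F)F)C(F)(F)F
Why: Base-induced E1cB cleavage of the N–H carbamate (the isocyanate is scavenged by Et2NH) should unmask the phenoxide, which is sulfonylated in the same flask to the o-silylaryl triflate aryne precursor.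

Step 9
Reactants: 6 {(1R,2R)-2-(benzyloxy)-1-[3,4-bis(benzyloxy)phenyl]-3-chloropropoxy}triethylsilane; 14 3,5-bis(benzyloxy)-2-(trimethylsilyl)phenyl trifluoromethanesulfonate
Product: 18 3,5,7,3',4'-penta-O-benzyl-(+)-catechin [(2R,3S)-3,5,7-tris(benzyloxy)-2-[3,4-bis(benzyloxy)phenyl]chromane], via cesium alkoxide 15 (not isolated), via 3,5-bis(benzyloxy)benzyne 16 (not isolated), via aryl anion adduct 17 (not isolated)
Conditions: CsF, 18-crown-6, THF, 0 to 40 °C; 14 (2 equiv) added slowly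
Reagents that add atoms: none
Why: Proposed new method: fluoride both cleaves the C2–O triethylsilyl ether of 6 to the cesium alkoxide 15 and triggers 1,2-elimination of 14 to the aryne 16, so that the alkoxide meets the aryne in a medium without O–H; 15 adds to the aryne carbon that becomes C8a (new O1–C8a bond), and the resulting aryl anion 17 at C4a displaces the primary chloride at C4 in a 6-exo-tet closure (new C4–C4a bond) that completes ring C at the flavan oxidation level. The closest known reaction types are the aryne annulation of salicylate esters to xanthones (O-addition to an aryne, then intramolecular capture of the aryl anion by a tethered electrophile) and the Parham cyclialkylation of an ortho-metalated aryl ether onto a primary halide; their union with an aliphatic alkoxide and an alkyl chloride is the new element. No stereocenter is formed: C2 and C3 come from 6 unchanged because neither the C2–O bond nor any bond at C3 is broken, so the anti (1R,2R) chain maps onto the 2,3-trans (2R,3S) ring. The regioselectivity needed (oxygen at C8a, carbon at C4a) is secured by the ring A benzyloxy group at C5, which is ortho to the aryne carbon C4a and meta to C8a: its inductive pull distorts the aryne and stabilizes negative charge at C4a, as in 3-alkoxyarynes. The chemoselectivity needed (aryl anion captured by carbon, not by a proton, and before 15 closes to an oxetane) rests on the aprotic unmasking of the alkoxide, on the slow 4-exo-tet displacement of a chloride against the 6-exo-tet one, and on a steady supply of aryne from excess 14.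

Step 10
Reactants: 19 (−)-epicatechin
Product: 20 5,7,3',4'-tetra-O-benzyl-(−)-epicatechin
Conditions: BnBr (4.2 equiv), K2CO3, DMF, 0 °C to rt
Reagents that add atoms: benzyl bromide, BrCc1ccccc1
Why: Williamson etherification: the carbonate ionizes only the four phenols, so the C3 alcohol should stay free.

Step 11
Reactants: 20 5,7,3',4'-tetra-O-benzyl-(−)-epicatechin
Product: 21 4β-(2-ethoxyethoxy)-5,7,3',4'-tetra-O-benzyl-(−)-epicatechin (2,3-cis-3,4-trans)
Conditions: DDQ, HOCH2CH2OEt, CH2Cl2, rt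
Reagents that add atoms: 2-ethoxyethanol, CCOCCO
Why: DDQ benzylic oxidation (hydride abstraction at C4, assisted by the ring A oxygens) should give a C4 cation that the alcohol traps trans to the C3 hydroxyl, i.e. as the 4β ether.

Step 12
Reactants: 21 4β-(2-ethoxyethoxy)-5,7,3',4'-tetra-O-benzyl-(−)-epicatechin; 18 3,5,7,3',4'-penta-O-benzyl-(+)-catechin
Product: 22 [5,7,3',4'-tetra-O-benzyl-epicatechin]-(4β→8)-[3,5,7,3',4'-penta-O-benzyl-catechin] (upper 3-OH free)
Conditions: TMSOTf, CH2Cl2, −78 °C; 18 in excess (recovered)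
Reagents that add atoms: none
Why: Lewis acid ionization of the C4 ether gives the flavan-4-yl cation, which C8 of 18 (the most nucleophilic ring A position) should attack in a Friedel–Crafts alkylation anti to the C3 oxygen of the electrophile, setting the 4β→8 bond.

Step 13
Reactants: 21 4β-(2-ethoxyethoxy)-5,7,3',4'-tetra-O-benzyl-(−)-epicatechin; 22 benzylated epicatechin-(4β→8)-catechin dimer
Product: 23 [tetra-O-benzyl-epicatechin]-(4β→8)-[tetra-O-benzyl-epicatechin]-(4β→8)-[penta-O-benzyl-catechin] (thirteen benzyl ethers, upper and middle 3-OH free)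
Conditions: TMSOTf, CH2Cl2, −78 °C; 22 in excess (recovered)
Reagents that add atoms: none
Why: The same cation-based Friedel–Crafts coupling: the only unsubstituted C8 of 22 (on its epicatechin unit) should attack the C4 cation anti to the C3 hydroxyl and give the second 4β→8 bond.

Step 14
Reactants: 23 benzylated trimer diol; 24 3,4,5-tris(benzyloxy)benzoic acid
Product: 25 nonadeca-O-benzyl derivative of the target (both gallates installed)
Conditions: 24 (4 equiv), DCC, DMAP, CH2Cl2, rt
Reagents that add atoms: none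
Why: Steglich esterification should acylate the only two free hydroxyls, C3–OH of the upper and middle units, the terminal C3 oxygen being blocked as its benzyl ether.

Step 15
Reactants: 25 nonadeca-O-benzyl derivative of the target
Product: 26 epicatechin 3-O-gallate-(4β→8)-epicatechin 3-O-gallate-(4β→8)-catechin (target)
Conditions: H2 (1 atm), Pd(OH)2/C, THF/MeOH/H2O, rt
Reagents that add atoms: none
Why: Catalytic hydrogenolysis should cleave all nineteen benzyl ethers (eighteen aryl, one alkyl) while the gallate esters and the acid-labile interflavan bonds survive the neutral conditions.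

**Compound list**

1 | 3,4-bis(benzyloxy)benzaldehyde | O=Cc1ccc(OCc2ccccc2)c(OCc2ccccc2)c1 | starting material
2 | rac-1-[3,4-bis(benzyloxy)phenyl]prop-2-en-1-ol | OC(C=C)c1ccc(OCc2ccccc2)c(OCc2ccccc2)c1 | intermediate
3 | (R)-[3,4-bis(benzyloxy)phenyl][(2S)-oxiran-2-yl]methanol | O[C@H](c1ccc(OCc2ccccc2)c(OCc2ccccc2)c1)[C@@H]1CO1 | intermediate
4 | {(R)-[3,4-bis(benzyloxy)phenyl][(2S)-oxiran-2-yl]methoxy}triethylsilane | CC[Si](CC)(CC)O[C@H](c1ccc(OCc2ccccc2)c(OCc2ccccc2)c1)[C@@H]1CO1 | intermediate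
5 | (1R,2R)-1-[3,4-bis(benzyloxy)phenyl]-3-chloro-1-(triethylsilyloxy)propan-2-ol | CC[Si](CC)(CC)O[C@H](c1ccc(OCc2ccccc2)c(OCc2ccccc2)c1)[C@@H](O)CCl | intermediate
6 | {(1R,2R)-2-(benzyloxy)-1-[3,4-bis(benzyloxy)phenyl]-3-chloropropoxy}triethylsilane | CC[Si](CC)(CC)O[C@H](c1ccc(OCc2ccccc2)c(OCc2ccccc2)c1)[C@@H](OCc1ccccc1)CCl | intermediate
7 | 3,5-bis(benzyloxy)phenol | Oc1cc(OCc2ccccc2)cc(OCc2ccccc2)c1 | starting material
8 | 3,5-bis(benzyloxy)phenyl N-isopropylcarbamate | CC(C)NC(=O)Oc1cc(OCc2ccccc2)cc(OCc2ccccc2)c1 | intermediate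
9 | N-(tert-butyldimethylsilyl) derivative of 8 (not isolated) | CC(C)N(C(=O)Oc1cc(OCc2ccccc2)cc(OCc2ccccc2)c1)[Si](C)(C)C(C)(C)C | intermediate
10 | 2-lithio derivative of 9 (not isolated) | CC(C)N(C(=O)Oc1cc(OCc2ccccc2)cc(OCc2ccccc2)c1[Li])[Si](C)(C)C(C)(C)C | intermediate
11 | 2-trimethylsilyl derivative of 9 (not isolated) | CC(C)N(C(=O)Oc1cc(OCc2ccccc2)cc(OCc2ccccc2)c1[Si](C)(C)C)[Si](C)(C)C(C)(C)C | intermediate
12 | 3,5-bis(benzyloxy)-2-(trimethylsilyl)phenyl N-isopropylcarbamate | CC(C)NC(=O)Oc1cc(OCc2ccccc2)cc(OCc2ccccc2)c1[Si](C)(C)C | intermediate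
13 | 3,5-bis(benzyloxy)-2-(trimethylsilyl)phenol, formed as its DBU salt (not isolated) | Oc1cc(OCc2ccccc2)cc(OCc2ccccc2)c1[Si](C)(C)C | intermediate
14 | 3,5-bis(benzyloxy)-2-(trimethylsilyl)phenyl trifluoromethanesulfonate | FC(F)(F)S(=O)(=O)Oc1cc(OCc2ccccc2)cc(OCc2ccccc2)c1[Si](C)(C)C | intermediate
15 | cesium (1R,2R)-2-(benzyloxy)-1-[3,4-bis(benzyloxy)phenyl]-3-chloropropan-1-olate (not isolated) | [Cs+].[O-][C@H](c1ccc(OCc2ccccc2)c(OCc2ccccc2)c1)[C@@H](OCc1ccccc1)CCl | intermediate
16 | 3,5-bis(benzyloxy)benzyne (1,2-didehydro-3,5-bis(benzyloxy)benzene; not isolated) | C1(OCc2ccccc2)=CC(OCc2ccccc2)=CC#C1 | intermediate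
17 | cesium 2,4-bis(benzyloxy)-6-{(1R,2R)-2-(benzyloxy)-1-[3,4-bis(benzyloxy)phenyl]-3-chloropropoxy}benzen-1-ide (aryl anion adduct; not isolated) | [Cs+].[C-]1=C(OCc2ccccc2)C=C(OCc2ccccc2)C=C1O[C@H](c1ccc(OCc2ccccc2)c(OCc2ccccc2)c1)[C@@H](OCc1ccccc1)CCl | intermediate
18 | 3,5,7,3',4'-penta-O-benzyl-(+)-catechin | c1(OCc5ccccc5)cc(OCc5ccccc5)c2c(c1)O[C@H](c1ccc(OCc5ccccc5)c(OCc5ccccc5)c1)[C@@H](OCc5ccccc5)C2 | intermediate
19 | (−)-epicatechin | C1c2c(O)cc(O)cc2O[C@H](c2ccc(O)c(O)c2)[C@@H]1O | starting material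
20 | 5,7,3',4'-tetra-O-benzyl-(−)-epicatechin | C1c2c(OCc5ccccc5)cc(OCc5ccccc5)cc2O[C@H](c2ccc(OCc5ccccc5)c(OCc5ccccc5)c2)[C@@H]1O | intermediate
21 | 4β-(2-ethoxyethoxy)-5,7,3',4'-tetra-O-benzyl-(−)-epicatechin | CCOCCO[C@H]1c2c(OCc5ccccc5)cc(OCc5ccccc5)cc2O[C@H](c2ccc(OCc5ccccc5)c(OCc5ccccc5)c2)[C@@H]1O | intermediate
22 | [5,7,3',4'-tetra-O-benzyl-epicatechin]-(4β→8)-[3,5,7,3',4'-penta-O-benzyl-catechin] | O[C@@H]1[C@@H](c2c(OCc5ccccc5)cc(OCc5ccccc5)c3c2O[C@H](c2ccc(OCc5ccccc5)c(OCc5ccccc5)c2)[C@@H](OCc5ccccc5)C3)c2c(OCc5ccccc5)cc(OCc5ccccc5)cc2O[C@@H]1c1ccc(OCc5ccccc5)c(OCc5ccccc5)c1 | intermediate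
23 | [tetra-O-benzyl-epicatechin]-(4β→8)-[tetra-O-benzyl-epicatechin]-(4β→8)-[penta-O-benzyl-catechin] | O[C@@H]1[C@@H](c2c(OCc5ccccc5)cc(OCc5ccccc5)c3c2O[C@H](c2ccc(OCc5ccccc5)c(OCc5ccccc5)c2)[C@@H](OCc5ccccc5)C3)c2c(OCc5ccccc5)cc(OCc5ccccc5)c([C@H]3c4c(OCc5ccccc5)cc(OCc5ccccc5)cc4O[C@H](c4ccc(OCc5ccccc5)c(OCc5ccccc5)c4)[C@@H]3O)c2O[C@@H]1c1ccc(OCc5ccccc5)c(OCc5ccccc5)c1 | intermediate
24 | 3,4,5-tris(benzyloxy)benzoic acid | O=C(O)c1cc(OCc2ccccc2)c(OCc2ccccc2)c(OCc2ccccc2)c1 | starting material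
25 | nonadeca-O-benzyl derivative of the target (all phenols and the terminal 3-OH benzylated) | O=C(O[C@@H]1[C@@H](c2c(OCc5ccccc5)cc(OCc5ccccc5)c3c2O[C@H](c2ccc(OCc5ccccc5)c(OCc5ccccc5)c2)[C@@H](OCc5ccccc5)C3)c2c(OCc5ccccc5)cc(OCc5ccccc5)c([C@H]3c4c(OCc5ccccc5)cc(OCc5ccccc5)cc4O[C@H](c4ccc(OCc5ccccc5)c(OCc5ccccc5)c4)[C@@H]3OC(=O)c3cc(OCc5ccccc5)c(OCc5ccccc5)c(OCc5ccccc5)c3)c2O[C@@H]1c1ccc(OCc5ccccc5)c(OCc5ccccc5)c1)c1cc(OCc5ccccc5)c(OCc5ccccc5)c(OCc5ccccc5)c1 | intermediate
26 | epicatechin 3-O-gallate-(4β→8)-epicatechin 3-O-gallate-(4β→8)-catechin | O=C(O[C@@H]1[C@@H](c2c(O)cc(O)c3c2O[C@H](c2ccc(O)c(O)c2)[C@@H](O)C3)c2c(O)cc(O)c([C@H]3c4c(O)cc(O)cc4O[C@H](c4ccc(O)c(O)c4)[C@@H]3OC(=O)c3cc(O)c(O)c(O)c3)c2O[C@@H]1c1ccc(O)c(O)c1)c1cc(O)c(O)c(O)c1 | target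

**Step count and risks**

Total: 15 steps. Longest linear sequence: 10 steps (1–5, 9, 12–15).

Step 9 (proposed new method). The aryl anion may pick up a proton instead of closing on the chloride, the unmasked alkoxide may close to an oxetane before it meets the aryne, or the anion may eliminate HCl across C3–C4. The fallback uses known reactions and forms the two bonds in separate steps. It sets out from epoxy alcohol 3 and aryne precursor 14. With CsF in MeCN at room temperature the aryne should insert into the O–H bond of 3 (known O-arylation of alcohols by arynes, the hydroxyl proton quenching the aryl anion) and give (R)-[3,4-bis(benzyloxy)phenyl][(2S)-oxiran-2-yl]methyl 3,5-bis(benzyloxy)phenyl ether F1. A catalytic Lewis acid (FeBr3/AgOTf in CH2Cl2, or BF3·OEt2 at −78 °C) should then bring about the known 6-endo intramolecular Friedel–Crafts epoxide–arene cyclization of this aryl glycidyl-type ether at the terminal epoxide carbon. Either ortho position of the symmetric phenoxy ring gives the same product, 5,7,3',4'-tetra-O-benzyl-(+)-catechin F2. NaH and BnBr in DMF return to 18.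

Step 13. The electrophile 21 still has a free C8 and can condense with itself or over-extend the chain, while the hindered dimer reacts slowly. The fallback caps C8 of the electrophile. It sets out from 20: NBS in CH2Cl2 at −78 °C should brominate C8 to 8-bromo-5,7,3',4'-tetra-O-benzyl-(−)-epicatechin F3. DDQ and 2-ethoxyethanol give its 4β-(2-ethoxyethoxy) derivative F4, which can no longer act as a nucleophile. TMSOTf coupling of F4 with 22 should give the 8-bromo trimer diol F5, and n-Bu3SnH/AIBN in toluene at 90 °C removes the bromine to return to 23.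

Step 14. Acylation of the two hindered axial C3 hydroxyls, each flanked by a C4 aryl group, may stop at the monoester. The fallback puts the gallates on before the interflavan bonds are made. It sets out from 21: Steglich esterification with 24 gives 3-O-[3,4,5-tris(benzyloxy)benzoyl]-4β-(2-ethoxyethoxy)-5,7,3',4'-tetra-O-benzyl-(−)-epicatechin F6. TMSOTf coupling of F6 with 18 (the C3 acyloxy group assists 3,4-trans attack) gives the mono-galloylated dimer F7, and a second coupling of F6 with F7 comes back to the route at 25.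

**Further compounds**

F1 | step 9 | (R)-[3,4-bis(benzyloxy)phenyl][(2S)-oxiran-2-yl]methyl 3,5-bis(benzyloxy)phenyl ether | c1c(OCc5ccccc5)cc(OCc5ccccc5)cc1O[C@H](c1ccc(OCc5ccccc5)c(OCc5ccccc5)c1)[C@@H]1CO1
F2 | step 9 | 5,7,3',4'-tetra-O-benzyl-(+)-catechin | c1(OCc5ccccc5)cc(OCc5ccccc5)c2c(c1)O[C@H](c1ccc(OCc5ccccc5)c(OCc5ccccc5)c1)[C@@H](O)C2
F3 | step 13 | 8-bromo-5,7,3',4'-tetra-O-benzyl-(−)-epicatechin | C1c2c(OCc5ccccc5)cc(OCc5ccccc5)c(Br)c2O[C@H](c2ccc(OCc5ccccc5)c(OCc5ccccc5)c2)[C@@H]1O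
F4 | step 13 | 8-bromo-4β-(2-ethoxyethoxy)-5,7,3',4'-tetra-O-benzyl-(−)-epicatechin | CCOCCO[C@H]1c2c(OCc5ccccc5)cc(OCc5ccccc5)c(Br)c2O[C@H](c2ccc(OCc5ccccc5)c(OCc5ccccc5)c2)[C@@H]1O
F5 | step 13 | 8-bromo derivative of trimer diol 23 (bromine on C8 of the top unit) | O[C@@H]1[C@@H](c2c(OCc5ccccc5)cc(OCc5ccccc5)c3c2O[C@H](c2ccc(OCc5ccccc5)c(OCc5ccccc5)c2)[C@@H](OCc5ccccc5)C3)c2c(OCc5ccccc5)cc(OCc5ccccc5)c([C@H]3c4c(OCc5ccccc5)cc(OCc5ccccc5)c(Br)c4O[C@H](c4ccc(OCc5ccccc5)c(OCc5ccccc5)c4)[C@@H]3O)c2O[C@@H]1c1ccc(OCc5ccccc5)c(OCc5ccccc5)c1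
F6 | step 14 | 3-O-[3,4,5-tris(benzyloxy)benzoyl]-4β-(2-ethoxyethoxy)-5,7,3',4'-tetra-O-benzyl-(−)-epicatechin | CCOCCO[C@H]1c2c(OCc5ccccc5)cc(OCc5ccccc5)cc2O[C@H](c2ccc(OCc5ccccc5)c(OCc5ccccc5)c2)[C@@H]1OC(=O)c1cc(OCc5ccccc5)c(OCc5ccccc5)c(OCc5ccccc5)c1
F7 | step 14 | [3-O-(tri-O-benzylgalloyl)-tetra-O-benzyl-epicatechin]-(4β→8)-[penta-O-benzyl-catechin] | O=C(O[C@@H]1[C@@H](c2c(OCc5ccccc5)cc(OCc5ccccc5)c3c2O[C@H](c2ccc(OCc5ccccc5)c(OCc5ccccc5)c2)[C@@H](OCc5ccccc5)C3)c2c(OCc5ccccc5)cc(OCc5ccccc5)cc2O[C@@H]1c1ccc(OCc5ccccc5)c(OCc5ccccc5)c1)c1cc(OCc5ccccc5)c(OCc5ccccc5)c(OCc5ccccc5)c1
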